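**Retrosynthetic overview**
1. Last bond: the benzylic C1–O ester bond, made by anodic C–H acyloxylation of alcohol 7; veratric acid 8 is delivered from a temporary diisopropylsilyl tether on the C3 oxygen, which sets C1.
2. 7 ⇒ C2–CH2Ar bond: SN2 opening of (2S,3S)-2,3-dimethyloxirane 5 by a benzylic Grignard reagent (C3 bought, C2 bought and inverted).
3. Benzylic chloride 4 ⇐ 3-hydroxy-4,5-dimethoxybenzaldehyde 1 (silylation, reduction, chlorination).
4. No ring is constructed: both arenes are bought; the only cyclic array is the six-membered transition state of the key step.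

Assumption: (2S,3S)-2,3-dimethyloxirane is bought as the single enantiomer (butane-2,3-diol pool); C1 (benzylic), C2, C3 denote the butyl chain carbons throughout.

**Step 1**
Reactants: 1 3-hydroxy-4,5-dimethoxybenzaldehyde
Product: 2 3,4-dimethoxy-5-(triisopropylsilyloxy)benzaldehyde
Conditions: iPr3SiCl, imidazole, DMF, rt
Reagents that add atoms: triisopropylsilyl chloride, CC(C)[Si](Cl)(C(C)C)C(C)C
Why: Standard imidazole-promoted O-silylation of the phenol; the bulky silyl ether survives hydride, Grignard and anodic conditions and falls to fluoride at the end.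

**Step 2**
Reactants: 2 3,4-dimethoxy-5-(triisopropylsilyloxy)benzaldehyde
Product: 3 [3,4-dimethoxy-5-(triisopropylsilyloxy)phenyl]methanol
Conditions: NaBH4, MeOH, 0 °C
Reagents that add atoms: none
Why: Borohydride reduction of the aldehyde to the benzylic alcohol; no stereocenter is formed and the aryl silyl ether is untouched.

**Step 3**
Reactants: 3 [3,4-dimethoxy-5-(triisopropylsilyloxy)phenyl]methanol
Product: 4 3,4-dimethoxy-5-(triisopropylsilyloxy)benzyl chloride
Conditions: SOCl2, CH2Cl2, 0 °C; concentrate, use crude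
Reagents that add atoms: thionyl chloride, O=S(Cl)Cl
Why: Deoxychlorination of an electron-rich benzylic alcohol through its chlorosulfite; the by-products are gases, so the labile chloride needs no aqueous work-up.

**Step 4**
Reactants: 4 3,4-dimethoxy-5-(triisopropylsilyloxy)benzyl chloride; 5 (2S,3S)-2,3-dimethyloxirane
Product: 7 (2S,3S)-4-[3,4-dimethoxy-5-(triisopropylsilyloxy)phenyl]-3-methylbutan-2-ol, via benzylic Grignard reagent 6 (not isolated)
Conditions: Mg, 2-MeTHF, 0 °C (slow addition); then CuI (10 mol %), 5, −30 °C → rt; 1 M HCl, 0 °C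
Reagents that add atoms: none
Why: Copper-catalysed SN2 opening of the trans-epoxide by the Grignard reagent inverts the attacked carbon and leaves the carbinol carbon untouched, so both centres come from the bought epoxide (C3 of the target stays S; the inverted carbon is S in 7 and becomes R C2 of the target by a priority change only).

**Step 5**
Reactants: 7 (2S,3S)-4-[3,4-dimethoxy-5-(triisopropylsilyloxy)phenyl]-3-methylbutan-2-ol; 8 3,4-dimethoxybenzoic acid
Product: 12 (1R,2R,3S)-3-hydroxy-1-(3-hydroxy-4,5-dimethoxyphenyl)-2-methylbutyl 3,4-dimethoxybenzoate, via alkoxysilyl triflate 9 (not isolated), via silyl ester tether 10 (not isolated), via silylated benzylic ester 11 (not isolated)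
Conditions: iPr2Si(OTf)2, 2,6-lutidine (3 equiv), CH2Cl2, −78 °C; then 8, −78 → 0 °C; graphite anode, Pt cathode, undivided cell, constant current (2 mA/cm2), 2.2 F/mol, 0 °C; then nBu4NF, AcOH, THF, 0 °C
Reagents that add atoms: none
Why: Proposed new method: silicon-tethered anodic benzylic C–H acyloxylation. The alcohol and veratric acid are joined on a diisopropylsilyl tether, and the lutidinium triflate formed in that silylation serves as supporting electrolyte and cathodic proton source. Two-electron anodic oxidation of the more electron-rich trialkoxyarene (arene radical cation, benzylic deprotonation by lutidine, second oxidation) gives the secondary benzylic cation stabilised by the para methoxy group. This cation sits with C2–H in the aryl plane (1,3-allylic strain) and is captured on the face carrying C3 by the silicon-bound carboxylate through a six-membered chair-like array C1–C2–C3–O–Si–O, silicon leaving as the silyl triflate. That puts the new C–O bond anti to the C2 methyl and anti to the C3 oxygen (1R), with the ester only on the benzylic oxygen; buffered fluoride then removes both silicon groups without acyl migration. The closest known reaction types are intermolecular anodic benzylic acetoxylation of alkoxytoluenes, silicon-tethered intramolecular delivery of oxygen nucleophiles to oxocarbenium ions, and 1,3-allylic-strain-controlled trapping of chiral secondary benzylic cations.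

**Compound list**
1 | 3-hydroxy-4,5-dimethoxybenzaldehyde | COc1cc(C=O)cc(O)c1OC | starting material
2 | 3,4-dimethoxy-5-(triisopropylsilyloxy)benzaldehyde | COc1cc(C=O)cc(O[Si](C(C)C)(C(C)C)C(C)C)c1OC | intermediate
3 | [3,4-dimethoxy-5-(triisopropylsilyloxy)phenyl]methanol | COc1cc(CO)cc(O[Si](C(C)C)(C(C)C)C(C)C)c1OC | intermediate
4 | 3,4-dimethoxy-5-(triisopropylsilyloxy)benzyl chloride | COc1cc(CCl)cc(O[Si](C(C)C)(C(C)C)C(C)C)c1OC | intermediate
5 | (2S,3S)-2,3-dimethyloxirane | C[C@@H]1O[C@H]1C | starting material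
6 | 3,4-dimethoxy-5-(triisopropylsilyloxy)benzylmagnesium chloride | COc1cc(C[Mg]Cl)cc(O[Si](C(C)C)(C(C)C)C(C)C)c1OC | intermediate
7 | (2S,3S)-4-[3,4-dimethoxy-5-(triisopropylsilyloxy)phenyl]-3-methylbutan-2-ol | COc1cc(C[C@H](C)[C@H](C)O)cc(O[Si](C(C)C)(C(C)C)C(C)C)c1OC | intermediate
8 | 3,4-dimethoxybenzoic acid (veratric acid) | COc1ccc(C(=O)O)cc1OC | starting material
9 | {[(2S,3S)-4-[3,4-dimethoxy-5-(triisopropylsilyloxy)phenyl]-3-methylbutan-2-yl]oxy}diisopropylsilyl trifluoromethanesulfonate | COc1cc(C[C@H](C)[C@H](C)O[Si](C(C)C)(C(C)C)OS(=O)(=O)C(F)(F)F)cc(O[Si](C(C)C)(C(C)C)C(C)C)c1OC | intermediate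
10 | {[(2S,3S)-4-[3,4-dimethoxy-5-(triisopropylsilyloxy)phenyl]-3-methylbutan-2-yl]oxy}diisopropylsilyl 3,4-dimethoxybenzoate | COc1cc(C[C@H](C)[C@H](C)O[Si](C(C)C)(C(C)C)OC(=O)c2ccc(OC)c(OC)c2)cc(O[Si](C(C)C)(C(C)C)C(C)C)c1OC | intermediate
11 | (1R,2S,3S)-3-{[diisopropyl(trifluoromethanesulfonyloxy)silyl]oxy}-1-[3,4-dimethoxy-5-(triisopropylsilyloxy)phenyl]-2-methylbutyl 3,4-dimethoxybenzoate | COc1cc([C@H](OC(=O)c2ccc(OC)c(OC)c2)[C@H](C)[C@H](C)O[Si](C(C)C)(C(C)C)OS(=O)(=O)C(F)(F)F)cc(O[Si](C(C)C)(C(C)C)C(C)C)c1OC | intermediate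
12 | (1R,2R,3S)-3-hydroxy-1-(3-hydroxy-4,5-dimethoxyphenyl)-2-methylbutyl 3,4-dimethoxybenzoate | COc1ccc(C(=O)O[C@@H](c2cc(O)c(OC)c(OC)c2)[C@H](C)[C@H](C)O)cc1OC | target

**Totals**
Total step count: 5. Longest linear sequence: 5 steps (1 → 2 → 3 → 4 → 7 → 12).

**Steps most likely to fail**

Step 5 (the proposed new method). The risks are incomplete facial control, proton loss from the cation to the styrene, over-oxidation of the product, biaryl coupling of the radical cation and acyl migration during desilylation. The fallback uses known chemistry, sets out from 7 and comes back at 12. Alcohol 7 is silylated with tBuMe2SiOTf and 2,6-lutidine to tert-butyl{[(2S,3S)-4-[3,4-dimethoxy-5-(triisopropylsilyloxy)phenyl]-3-methylbutan-2-yl]oxy}dimethylsilane F5. The benzylic methylene is oxidised with DDQ in wet CH2Cl2 to (2R,3S)-3-(tert-butyldimethylsilyloxy)-1-[3,4-dimethoxy-5-(triisopropylsilyloxy)phenyl]-2-methylbutan-1-one F6. Felkin–Anh reduction with LiBH(sBu)3 in THF at −78 °C (hydride anti to the siloxyethyl group, reinforced by the 1,3-anti preference of the beta-silyloxy group) gives (1R,2S,3S)-3-(tert-butyldimethylsilyloxy)-1-[3,4-dimethoxy-5-(triisopropylsilyloxy)phenyl]-2-methylbutan-1-ol F7. Acylation with 3,4-dimethoxybenzoyl chloride, Et3N and DMAP gives (1R,2S,3S)-3-(tert-butyldimethylsilyloxy)-1-[3,4-dimethoxy-5-(triisopropylsilyloxy)phenyl]-2-methylbutyl 3,4-dimethoxybenzoate F8, and nBu4NF/AcOH removes both silyl groups to give 12.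

Step 4. The risks are Wurtz coupling of the benzylic Grignard reagent, MgCl2-promoted rearrangement of the epoxide to butan-2-one and slow opening of a 2,3-disubstituted epoxide. The fallback replaces the Grignard reagent by a sulfone-stabilised carbanion, sets out from 4 and comes back at 7. Chloride 4 and PhSO2Na in DMF give 3,4-dimethoxy-5-(triisopropylsilyloxy)benzyl phenyl sulfone F3. Deprotonation with nBuLi at −78 °C and opening of 5 in the presence of BF3·OEt2 gives (2S,3R)-4-[3,4-dimethoxy-5-(triisopropylsilyloxy)phenyl]-3-methyl-4-(phenylsulfonyl)butan-2-ol F4 as a mixture of epimers at the sulfonyl-bearing carbon. Reductive desulfonylation with Na(Hg) and Na2HPO4 in MeOH removes that centre and gives 7.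

Step 3. The electron-rich benzylic chloride may hydrolyse or self-alkylate before use. The fallback avoids any benzylic halide by an acyl-anion route, sets out from 2 and comes back at 7. Aldehyde 2, propane-1,3-dithiol and BF3·OEt2 give 2-[3,4-dimethoxy-5-(triisopropylsilyloxy)phenyl]-1,3-dithiane F1. Lithiation with nBuLi in THF at −30 °C and SN2 opening of 5 gives (2S,3R)-3-{2-[3,4-dimethoxy-5-(triisopropylsilyloxy)phenyl]-1,3-dithian-2-yl}butan-2-ol F2. Desulfurisation with NiCl2·6H2O and NaBH4 in MeOH/THF gives 7.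

**Further compounds**
F1 | step 3 | 2-[3,4-dimethoxy-5-(triisopropylsilyloxy)phenyl]-1,3-dithiane | COc1cc(C2SCCCS2)cc(O[Si](C(C)C)(C(C)C)C(C)C)c1OC
F2 | step 3 | (2S,3R)-3-{2-[3,4-dimethoxy-5-(triisopropylsilyloxy)phenyl]-1,3-dithian-2-yl}butan-2-ol | COc1cc(C2([C@H](C)[C@H](C)O)SCCCS2)cc(O[Si](C(C)C)(C(C)C)C(C)C)c1OC
F3 | step 4 | 3,4-dimethoxy-5-(triisopropylsilyloxy)benzyl phenyl sulfone | COc1cc(CS(=O)(=O)c2ccccc2)cc(O[Si](C(C)C)(C(C)C)C(C)C)c1OC
F4 | step 4 | (2S,3R)-4-[3,4-dimethoxy-5-(triisopropylsilyloxy)phenyl]-3-methyl-4-(phenylsulfonyl)butan-2-ol (epimer mixture at C4) | COc1cc(C([C@H](C)[C@H](C)O)S(=O)(=O)c2ccccc2)cc(O[Si](C(C)C)(C(C)C)C(C)C)c1OC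
F5 | step 5 | tert-butyl{[(2S,3S)-4-[3,4-dimethoxy-5-(triisopropylsilyloxy)phenyl]-3-methylbutan-2-yl]oxy}dimethylsilane | COc1cc(C[C@H](C)[C@H](C)O[Si](C)(C)C(C)(C)C)cc(O[Si](C(C)C)(C(C)C)C(C)C)c1OC
F6 | step 5 | (2R,3S)-3-(tert-butyldimethylsilyloxy)-1-[3,4-dimethoxy-5-(triisopropylsilyloxy)phenyl]-2-methylbutan-1-one | COc1cc(C(=O)[C@H](C)[C@H](C)O[Si](C)(C)C(C)(C)C)cc(O[Si](C(C)C)(C(C)C)C(C)C)c1OC
F7 | step 5 | (1R,2S,3S)-3-(tert-butyldimethylsilyloxy)-1-[3,4-dimethoxy-5-(triisopropylsilyloxy)phenyl]-2-methylbutan-1-ol | COc1cc([C@H](O)[C@H](C)[C@H](C)O[Si](C)(C)C(C)(C)C)cc(O[Si](C(C)C)(C(C)C)C(C)C)c1OC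
F8 | step 5 | (1R,2S,3S)-3-(tert-butyldimethylsilyloxy)-1-[3,4-dimethoxy-5-(triisopropylsilyloxy)phenyl]-2-methylbutyl 3,4-dimethoxybenzoate | COc1cc([C@H](OC(=O)c2ccc(OC)c(OC)c2)[C@H](C)[C@H](C)O[Si](C)(C)C(C)(C)C)cc(O[Si](C(C)C)(C(C)C)C(C)C)c1OC
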